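Ring C of the flavanone half (O1–C2–C3–C4–C4a–C8a) is an isomer of an ortho-(1-arylvinyloxy)benzaldehyde, so everything rests on cutting C3–C4 between the methylene and the ketone carbon. An enantioselective rhodium-catalysed intramolecular hydroacylation adds the formyl C–H of ring A across the C2=C3 enol ether. The normally electrophilic formyl carbon reacts as an acyl-metal, ring C closes, and the lone stereocentre C2 is set, with no by-product. The step exploits the O1 and aryl donors on C2, which steer hydride to C2 and rhodium to C3. The precursor, a pentabenzylated aldehyde–enol ether already carrying the 6-linked apigenin unit, comes from Petasis methylenation of an aryl benzoate and a Suzuki coupling.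

Key step: step 10

Assumption: the DTBM-SEGPHOS enantiomer that gives the (S)-product is chosen by trial.
Assumption: the 3'–6'' biaryl axis carries three ortho oxygen substituents and no axial descriptor in the target, so it is treated as configurationally labile.

Step 1
Reactants: 1 apigenin
Product: 2 7,4'-di-O-benzylapigenin
Conditions: BnBr (2.2 equiv), K2CO3, DMF, rt
Reagents that add atoms: benzyl bromide BrCc1ccccc1
Why: Williamson etherification of the two acidic phenols at C7 and C4', while the C5 hydroxyl stays free because its hydrogen bond to the C4 carbonyl lowers its acidity and nucleophilicity.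

Step 2
Reactants: 2 7,4'-di-O-benzylapigenin
Product: 3 7,4'-di-O-benzyl-6-iodoapigenin
Conditions: BnMe3N·ICl2 (1.1 equiv), CaCO3, CH2Cl2–MeOH, rt
Reagents that add atoms: benzyltrimethylammonium dichloroiodate C[N+](C)(C)Cc1ccccc1.Cl[I-]Cl
Why: Electrophilic aromatic iodination with a mild I+ source, a known 6-selective reaction of 5-hydroxy-7-alkoxyflavones in which the free chelated C5 hydroxyl directs attack to its ortho position C6 rather than to C8, and CaCO3 removes the HCl formed.

Step 3
Reactants: 3 7,4'-di-O-benzyl-6-iodoapigenin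
Product: 4 5,7,4'-tri-O-benzyl-6-iodoapigenin
Conditions: BnBr (1.5 equiv), K2CO3, Bu4NI (cat.), DMF, 70 °C
Reagents that add atoms: benzyl bromide BrCc1ccccc1
Why: Williamson etherification under forcing conditions breaks the chelate and caps the last phenol, so that the iodide enters the coupling as a neutral, non-acidic partner.

Step 4
Reactants: 5 2,4-dihydroxy-6-methoxybenzaldehyde
Product: 6 4-(benzyloxy)-2-hydroxy-6-methoxybenzaldehyde
Conditions: BnBr (1.0 equiv), K2CO3 (1.1 equiv), acetone, rt
Reagents that add atoms: benzyl bromide BrCc1ccccc1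
Why: Williamson etherification with one equivalent of halide takes the more acidic, non-chelated C4 hydroxyl para to the formyl group, the C2 hydroxyl being held in a hydrogen bond to the aldehyde.

Step 5
Reactants: 7 3-bromo-4-hydroxybenzoic acid
Product: 9 4-(benzyloxy)-3-bromobenzoic acid, via benzyl ester 8 (not isolated)
Conditions: BnBr (2.2 equiv), K2CO3, DMF, 60 °C; then aq NaOH, MeOH, 60 °C; HCl work-up
Reagents that add atoms: benzyl bromide BrCc1ccccc1; sodium hydroxide [Na+].[OH-]
Why: Williamson etherification and carboxylate alkylation followed by saponification of the benzyl ester in the same flask leave the aryl benzyl ether and the aryl bromide untouched.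

Step 6
Reactants: 6 4-(benzyloxy)-2-hydroxy-6-methoxybenzaldehyde; 9 4-(benzyloxy)-3-bromobenzoic acid
Product: 10 5-(benzyloxy)-2-formyl-3-methoxyphenyl 4-(benzyloxy)-3-bromobenzoate
Conditions: EDC, DMAP (cat.), CH2Cl2, 0 °C to rt
Reagents that add atoms: none
Why: Steglich esterification through the O-acylisourea and the acylpyridinium ion acylates the chelated phenol under neutral conditions that leave the aldehyde alone.

Step 7
Reactants: 10 5-(benzyloxy)-2-formyl-3-methoxyphenyl 4-(benzyloxy)-3-bromobenzoate
Product: 11 5-(benzyloxy)-2-(dimethoxymethyl)-3-methoxyphenyl 4-(benzyloxy)-3-bromobenzoate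
Conditions: HC(OMe)3, PPTS (cat.), CH2Cl2, rt; Et3N quench
Reagents that add atoms: trimethyl orthoformate COC(OC)OC
Why: Acid-catalysed acetalisation driven by the orthoformate masks the formyl group, which would otherwise be methylenated before the ester in step 8, and the aryl ester and benzyl ethers are inert to PPTS at room temperature.

Step 8
Reactants: 11 5-(benzyloxy)-2-(dimethoxymethyl)-3-methoxyphenyl 4-(benzyloxy)-3-bromobenzoate
Product: 13 4-(benzyloxy)-2-{[1-(4-(benzyloxy)-3-bromophenyl)ethenyl]oxy}-6-methoxybenzaldehyde, via acetal enol ether 12 (not isolated)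
Conditions: Cp2TiMe2 (2.5 equiv), toluene, 70 °C, dark; filtration; then PPTS (cat.), acetone–H2O, 0 °C; Et3N-washed silica
Reagents that add atoms: dimethyltitanocene [CH3-].[CH3-].[Ti+4].c1cc[cH-]c1.c1cc[cH-]c1; water O
Why: Petasis methylenation (thermally formed Cp2Ti=CH2, oxatitanacyclobutane, cycloreversion) turns aryl benzoates into 1-aryloxy-1-arylethenes without acid, and the dimethyl acetal of a 2,4,6-trioxygenated benzaldehyde ionises far faster than the aryl enol ether is protonated, so a brief buffered hydrolysis should free only the aldehyde.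

Step 9
Reactants: 13 4-(benzyloxy)-2-{[1-(4-(benzyloxy)-3-bromophenyl)ethenyl]oxy}-6-methoxybenzaldehyde; 4 5,7,4'-tri-O-benzyl-6-iodoapigenin
Product: 15 4-(benzyloxy)-2-[(1-{4-(benzyloxy)-3-[5,7-bis(benzyloxy)-2-(4-(benzyloxy)phenyl)-4-oxo-4H-chromen-6-yl]phenyl}ethenyl)oxy]-6-methoxybenzaldehyde, via pinacol boronate 14 (not isolated)
Conditions: Pd(OAc)2, SPhos, B2pin2 (1.05 equiv), KOAc, 1,4-dioxane, 90 °C; then 4, aq K3PO4, 90 °C
Reagents that add atoms: bis(pinacolato)diboron CC1(C)OB(OC1(C)C)B1OC(C)(C)C(C)(C)O1 (its atoms are kept only in 14)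
Why: Miyaura borylation of the aryl bromide and Suzuki–Miyaura coupling with the aryl iodide in one flask, with the bulky electron-rich SPhos ligand chosen for the triply ortho-substituted biaryl, run under basic conditions that the enol ether and the non-enolisable aldehyde tolerate.

Step 10
Reactants: 15 4-(benzyloxy)-2-[(1-{4-(benzyloxy)-3-[5,7-bis(benzyloxy)-2-(4-(benzyloxy)phenyl)-4-oxo-4H-chromen-6-yl]phenyl}ethenyl)oxy]-6-methoxybenzaldehyde
Product: 16 (2S)-7-(benzyloxy)-2-{4-(benzyloxy)-3-[5,7-bis(benzyloxy)-2-(4-(benzyloxy)phenyl)-4-oxo-4H-chromen-6-yl]phenyl}-5-methoxychroman-4-one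
Conditions: [Rh(cod)Cl]2 (5 mol %), DTBM-SEGPHOS (10 mol %, whichever enantiomer leads to the 2S flavanone), NaB[3,5-(CF3)2C6H3]4 (10 mol %), 1,4-dioxane, 4 Å sieves, 80 °C, Ar
Reagents that add atoms: none
Why: Proposed new method: the cationic monovalent rhodium–bisphosphine complex adds oxidatively into the formyl C–H bond of 15, giving an acyl rhodium hydride in which the formyl carbon is metal-bound (polarity reversal); the tethered C2=C3 enol ether then binds, hydride migrates to C2, and reductive elimination from the seven-membered acyl–alkyl rhodacycle forges C3–C4. The closest known reaction type is the rhodium-catalysed enantioselective intramolecular hydroacylation of ortho-allylbenzaldehydes bearing 1,1-disubstituted alkenes to 3-substituted tetralones, and of alpha-substituted 2-vinylbenzaldehydes to 3-substituted indanones; an aryl 1-arylvinyl ether has not served as the alkene. Ring C closes in a formal 6-endo-trig mode. The only new stereocentre, C2, is created in the hydride insertion, and the alkene face presented to Rh–H is dictated by the twofold-symmetric quadrant array of DTBM-SEGPHOS (catalyst control, no substrate bias). The step needs rhodium to bond to the CH2 terminus rather than to C2, which would lead to a 2-methyl-2-arylbenzofuran-3-one; the O1 and aryl donors make C2 the hydride-accepting carbon, and the strain of a tertiary Rh–C bond reinforces this choice. Alkene isomerisation is impossible because the alkene has no allylic hydrogen, the flavone C2''=C3'' bond is trisubstituted, untethered and part of a vinylogous ester and so is not engaged, and chelation by the alkene should hold back decarbonylation.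

Step 11
Reactants: 16 (2S)-7-(benzyloxy)-2-{4-(benzyloxy)-3-[5,7-bis(benzyloxy)-2-(4-(benzyloxy)phenyl)-4-oxo-4H-chromen-6-yl]phenyl}-5-methoxychroman-4-one
Product: 17 (2S)-2-{3-[5,7-dihydroxy-2-(4-hydroxyphenyl)-4-oxo-4H-chromen-6-yl]-4-hydroxyphenyl}-7-hydroxy-5-methoxychroman-4-one (target)
Conditions: H2 (1 atm), Pd/C (10 wt %), THF–MeOH, rt
Reagents that add atoms: none
Why: Catalytic hydrogenolysis cleaves all five benzyl ethers under neutral conditions, which spare the C5 methyl ether, the flavone C2''=C3'' bond and the benzylic C2–O1 bond of ring C at atmospheric pressure and, being free of base, cannot open ring C to the chalcone, so C2 keeps its S configuration.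

Compound list
1 | apigenin | O=c1cc(-c2ccc(O)cc2)oc2cc(O)cc(O)c12 | starting material
2 | 7,4'-di-O-benzylapigenin | O=c1cc(-c2ccc(OCc3ccccc3)cc2)oc2cc(OCc3ccccc3)cc(O)c12 | intermediate
3 | 7,4'-di-O-benzyl-6-iodoapigenin | O=c1cc(-c2ccc(OCc3ccccc3)cc2)oc2cc(OCc3ccccc3)c(I)c(O)c12 | intermediate
4 | 5,7,4'-tri-O-benzyl-6-iodoapigenin | O=c1cc(-c2ccc(OCc3ccccc3)cc2)oc2cc(OCc3ccccc3)c(I)c(OCc3ccccc3)c12 | intermediate
5 | 2,4-dihydroxy-6-methoxybenzaldehyde | COc1cc(O)cc(O)c1C=O | starting material
6 | 4-(benzyloxy)-2-hydroxy-6-methoxybenzaldehyde | COc1cc(OCc2ccccc2)cc(O)c1C=O | intermediate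
7 | 3-bromo-4-hydroxybenzoic acid | OC(=O)c1ccc(O)c(Br)c1 | starting material
8 | benzyl 4-(benzyloxy)-3-bromobenzoate (not isolated) | O=C(OCc1ccccc1)c1ccc(OCc2ccccc2)c(Br)c1 | intermediate
9 | 4-(benzyloxy)-3-bromobenzoic acid | OC(=O)c1ccc(OCc2ccccc2)c(Br)c1 | intermediate
10 | 5-(benzyloxy)-2-formyl-3-methoxyphenyl 4-(benzyloxy)-3-bromobenzoate | COc1cc(OCc2ccccc2)cc(OC(=O)c2ccc(OCc3ccccc3)c(Br)c2)c1C=O | intermediate
11 | 5-(benzyloxy)-2-(dimethoxymethyl)-3-methoxyphenyl 4-(benzyloxy)-3-bromobenzoate | COc1cc(OCc2ccccc2)cc(OC(=O)c2ccc(OCc3ccccc3)c(Br)c2)c1C(OC)OC | intermediate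
12 | 5-(benzyloxy)-1-{[1-(4-(benzyloxy)-3-bromophenyl)ethenyl]oxy}-2-(dimethoxymethyl)-3-methoxybenzene (not isolated) | COc1cc(OCc2ccccc2)cc(OC(=C)c2ccc(OCc3ccccc3)c(Br)c2)c1C(OC)OC | intermediate
13 | 4-(benzyloxy)-2-{[1-(4-(benzyloxy)-3-bromophenyl)ethenyl]oxy}-6-methoxybenzaldehyde | COc1cc(OCc2ccccc2)cc(OC(=C)c2ccc(OCc3ccccc3)c(Br)c2)c1C=O | intermediate
14 | pinacol boronate of 13, Bpin in place of Br (not isolated) | COc1cc(OCc2ccccc2)cc(OC(=C)c2ccc(OCc3ccccc3)c(B3OC(C)(C)C(C)(C)O3)c2)c1C=O | intermediate
15 | pentabenzyl aldehyde–enol ether carrying the 6-linked flavone | COc1cc(OCc2ccccc2)cc(OC(=C)c2ccc(OCc3ccccc3)c(-c3c(OCc4ccccc4)cc4oc(-c5ccc(OCc6ccccc6)cc5)cc(=O)c4c3OCc3ccccc3)c2)c1C=O | intermediate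
16 | (2S)-pentabenzyl flavanone–flavone | COc1cc(OCc2ccccc2)cc2c1C(=O)C[C@@H](c1ccc(OCc3ccccc3)c(-c3c(OCc4ccccc4)cc4oc(-c5ccc(OCc6ccccc6)cc5)cc(=O)c4c3OCc3ccccc3)c1)O2 | intermediate
17 | (2S)-2,3-dihydrorobustaflavone 5-O-methyl ether, CNP0332590.1 | COc1cc(O)cc2c1C(=O)C[C@@H](c1ccc(O)c(-c3c(O)cc4oc(-c5ccc(O)cc5)cc(=O)c4c3O)c1)O2 | target

Total step count: 11. Longest linear sequence: 7 steps (steps 4 or 5, then 6, 7, 8, 9, 10, 11).

Steps most likely to fail

Step 10. What may go wrong:
- decarbonylation of the acyl rhodium hydride;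
- slow insertion of the hindered enol ether;
- acid-triggered attack of the enol ether on the aldehyde;
- poor facial selectivity.

The fallback runs from 15 back to 16 and forms the same C3–C4 bond by known radical chemistry. A thiol-catalysed radical-chain hydroacylation is used (tert-dodecanethiol, 1,1'-azobis(cyclohexanecarbonitrile), toluene, 100 °C). This polarity-reversal catalysis is known for adding aldehydes to electron-rich alkenes and for cyclising alkenals. The acyl radical should attack the CH2 terminus in 6-endo fashion and give the racemic pentabenzyl flavanone F1. Kinetic resolution by asymmetric transfer hydrogenation follows (Cp*RhCl[(R,R)-TsDPEN], HCO2H–Et3N, EtOAc, rt, stopped near half conversion), a reaction known for racemic flavanones. It should reduce the (R)-ketone to the cis-(2R,4R)-flavan-4-ol F2 and leave 16, which is separated by chromatography.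

Step 8. Methylenation may stall on the hindered ester, or the enol ether may be hydrolysed together with the acetal. The fallback runs from 6 back to 13 and needs neither an aldehyde mask nor acid. Commercial 1-(3-bromo-4-hydroxyphenyl)ethan-1-one F3 is benzylated (BnBr, K2CO3, acetone) to the benzyl ether ketone F4. This is brominated (CuBr2, EtOAc–CHCl3, reflux) to the phenacyl bromide F5 and reduced (NaBH4, MeOH, 0 °C) to the racemic bromohydrin F6. Mitsunobu etherification of 6 with F6 (PPh3, DIAD, THF) gives the racemic beta-bromo ether F7, whose configuration is irrelevant. E2 elimination (KOtBu, THF, 0 °C), the classical route from 2-haloethyl aryl ethers to aryl vinyl ethers, then gives 13.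

Step 9. What may go wrong is protodeboronation of the boronate, slow transmetalation at the doubly ortho-substituted iodide, or homocoupling in the one-flask format. The fallback runs from 13 and 4 back to 15 by a base-free union through tin. Stannylation of 13 (Me3SnSnMe3, Pd(PPh3)4, toluene, 100 °C) gives the isolable aryltrimethylstannane F8. A copper-assisted Stille coupling with 4 (Pd(PPh3)4, CuI, CsF, DMF, 45 °C) then gives 15.

Further compounds
F1 | step 10 | racemic pentabenzyl flavanone–flavone | COc1cc(OCc2ccccc2)cc2c1C(=O)CC(c1ccc(OCc3ccccc3)c(-c3c(OCc4ccccc4)cc4oc(-c5ccc(OCc6ccccc6)cc5)cc(=O)c4c3OCc3ccccc3)c1)O2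
F2 | step 10 | cis-(2R,4R)-pentabenzyl flavan-4-ol–flavone | COc1cc(OCc2ccccc2)cc2c1[C@H](O)C[C@H](c1ccc(OCc3ccccc3)c(-c3c(OCc4ccccc4)cc4oc(-c5ccc(OCc6ccccc6)cc5)cc(=O)c4c3OCc3ccccc3)c1)O2
F3 | step 8 | 1-(3-bromo-4-hydroxyphenyl)ethan-1-one | CC(=O)c1ccc(O)c(Br)c1
F4 | step 8 | 1-[4-(benzyloxy)-3-bromophenyl]ethan-1-one | CC(=O)c1ccc(OCc2ccccc2)c(Br)c1
F5 | step 8 | 1-[4-(benzyloxy)-3-bromophenyl]-2-bromoethan-1-one | O=C(CBr)c1ccc(OCc2ccccc2)c(Br)c1
F6 | step 8 | racemic 1-[4-(benzyloxy)-3-bromophenyl]-2-bromoethan-1-ol | OC(CBr)c1ccc(OCc2ccccc2)c(Br)c1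
F7 | step 8 | racemic 4-(benzyloxy)-2-{1-[4-(benzyloxy)-3-bromophenyl]-2-bromoethoxy}-6-methoxybenzaldehyde | COc1cc(OCc2ccccc2)cc(OC(CBr)c2ccc(OCc3ccccc3)c(Br)c2)c1C=O
F8 | step 9 | 4-(benzyloxy)-2-{[1-(4-(benzyloxy)-3-(trimethylstannyl)phenyl)ethenyl]oxy}-6-methoxybenzaldehyde | COc1cc(OCc2ccccc2)cc(OC(=C)c2ccc(OCc3ccccc3)c([Sn](C)(C)C)c2)c1C=O
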